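A one-step world has nothing to count: substrate and partner give product, and the share asked for is trivial. These flasks are not that world, since teal shows trapped intermediate at 2.6% beside product at 66.1% after 2.50 h.

| setting | teal | amber | green | birch | larch | alder | maple | ash |
|---|---|---|---|---|---|---|---|---|
| substrate | 10 mM | 10 mM | 10 mM | 10 mM (fed, over 1.0 h) | 10 mM (in portions, 3, over 1.0 h) | 10 mM (fed, over 15 min) | 10 mM | 10 mM |
| partner | 8 mM | 4 mM | 6 mM | 8.00 mM | 8.00 mM | 8.00 mM | 8.00 mM | 8.00 mM (fed, over 1.0 h) |
| capture agent | 0.50 mM | 0.50 mM | 0.50 mM | 0.500 mM | 0.500 mM | 0.500 mM | 0.500 mM | 0.500 mM |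
| remark | run made earlier | run made earlier | run made earlier | all else is in the flask from the start; the feed brings no volume worth counting | first portion at the start, last at 1.0 h | all else is in the flask from the start; the feed brings no volume worth counting | everything together at the start | all else is in the flask from the start; the feed brings no volume worth counting |
| time |  |  |  | 2.5 h | 2.5 h | 2.5 h | 2.5 h | 2.5 h |

| run | time / h | product / % | trapped intermediate / % |
|---|---|---|---|
| teal | 0.333 | 10.5 | 1.6 |
| teal | 0.667 | 26.6 | 2.3 |
| teal | 1.00 | 39.1 | 2.4 |
| teal | 1.33 | 49.7 | 3.3 |
| teal | 2.00 | 60.8 | 4.2 |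
| teal | 2.50 | 66.1 | 2.6 |
| amber | 0.417 | 7.4 | 0.5 |
| amber | 0.833 | 19.6 | 2.3 |
| amber | 1.33 | 27.6 | 1.4 |
| amber | 1.50 | 29.4 | 2.9 |
| amber | 2.00 | 33.1 | 2.6 |
| amber | 2.50 | 34.8 | 2.4 |
| amber | 3.00 | 36.8 | 1.8 |
| green | 0.167 | 3.2 | 0.9 |
| green | 0.500 | 15.2 | 1.1 |
| green | 0.833 | 26.5 | 2.0 |
| green | 1.33 | 39.0 | 2.9 |
| green | 2.00 | 48.4 | 3.1 |
| green | 2.50 | 51.5 | 2.7 |
| green | 3.00 | 53.9 | 3.2 |

(standard deviation of a reading: 0.5 percentage points)



- the flask with the highest share of product in product plus trapped intermediate ("all alike" if they lie within 1.5 percentage points) (birch / larch / alder / maple / ash / all alike)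
- share of product in product plus trapped intermediate at the end, birch
- share of product in product plus trapped intermediate at the end, larch
- share of product in product plus trapped intermediate at the end, alder
- share of product in product plus trapped intermediate at the end, maple
- share of product in product plus trapped intermediate at the end, ash

**What do you count?** Turns of the capture agent against product. Over teal's last 3 readings, trapped intermediate averages 0.337 mM and product 5.89 mM, out of a capture charge of 0.500 mM. That gives κ = 0.190 /mM, the fraction of the free capture agent bound per mM of product made, a selectivity factor. Hence c(trapped intermediate) = c(capture agent, charged)·(1 − exp(−κ·c(product))).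

**Why should κ be constant?** I suppose that product and trapped intermediate both form from one unseen open intermediate, each first order in it, so that its concentration cancels from the ratio. That is a supposition, but amber, with half the partner, reads 0.173 /mM. The scatter of teal's value is about 0.0300 /mM.

**Then what does dosing do?** It moves the clock, not the count. The slow feeds and larch's portions hold the charge back by 0.500 h on average. I therefore place birch, larch and ash about where teal stood at 2.00 h, with product 6.08 mM. Maple is teal's recipe, with product 6.61 mM, and alder lies between them.

**And the shares?** I reckon maple at 0.358 mM trapped, a share of 94.9%. I reckon the late flasks at 0.343 mM, a share of 94.7%. The gap is 0.2 percentage points, less than the margin of 1.5 points, so I commit to all alike.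

The forecast said all alike, with birch at 94.6% and maple at 94.7%, on the ground that “dosing should barely change selectivity”.

The simulation gives all alike: birch 94.5%, larch 94.5%, alder 94.7%, maple 94.7%, ash 94.5%.

    substrate + partner → open intermediate + released group (k = 3.91 /M/min)
    open intermediate → product (k = 0.0322 /min)
    open intermediate + capture agent → trapped intermediate (k = 6.45 /M/min)

In maple, the half-life of the open intermediate by the step to product is 0.36 h at 0.334 h, ten times shorter than the 3.6 h it has by trapping alone with the other concentrations as charged. With κ, maple's product of 65.9% at 2.50 h reckons to 28.6% of the capture agent free, and the flask holds 26.7%. Maple with 2.0 mM of capture agent made 56.6% product, for which the same κ gives a share of 81.1%, and that flask stands at 80.7%.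

All runs were computed with made-up constants, noise included.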